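**Retrosynthetic overview**
- Last C–O events: the two phenols are released from aryl acetates, and the quinone comes from oxidative demethylation of a dimethoxy ring, so no free hydroquinone ever sits next to the benzylic ester.
- Side chain: the ester is made by Steglich acylation of the (S)-carbinol with 3-methylbut-2-enoic acid; the trisubstituted olefin comes from cross-metathesis of a homoallylic alcohol with 2-methyl-2-butene.
- Key C–C bond (carbinol carbon to CH2): reagent-controlled asymmetric allylboration of an aryl aldehyde with an allyl fragment; this sets the only stereocentre.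
- Aryl aldehyde: Rieche formylation of 1,4-diacetoxy-5,8-dimethoxynaphthalene, made from 1,5-dihydroxynaphthalene by O-methylation, 4,8-dibromination, methoxylation, oxidation to the quinone and reductive acetylation.
- Ring order: no ring is built; both carbocycles are bought as the naphthalene, and the ring carrying the side chain is turned into the quinone ring in the penultimate step.

Assumption: the drawn 5,8-dihydroxy-1,4-quinone stands for the rapidly equilibrating naphthazarin tautomers, and the stereocentre is (S) (alkannin series).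

**Route**

Step 1
Reactants: 1 1,5-dihydroxynaphthalene
Product: 2 1,5-dimethoxynaphthalene
Conditions: Me2SO4 (2.5 equiv), K2CO3 (4 equiv), acetone, reflux
Reagents that add atoms: dimethyl sulfate, COS(=O)(=O)OC
Why: Williamson-type O-methylation of both naphthols is essentially quantitative and creates no stereocentre.

Step 2
Reactants: 2 1,5-dimethoxynaphthalene
Product: 3 4,8-dibromo-1,5-dimethoxynaphthalene
Conditions: NBS (2.05 equiv), MeCN, 0 °C to rt
Reagents that add atoms: N-bromosuccinimide, O=C1CCC(=O)N1Br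
Why: Electrophilic aromatic bromination, in which each methoxy group directs para within its own ring, so C4 and C8 are brominated selectively.

Step 3
Reactants: 3 4,8-dibromo-1,5-dimethoxynaphthalene
Product: 4 1,4,5,8-tetramethoxynaphthalene
Conditions: NaOMe (10 equiv), CuI (20 mol%), MeOH/DMF, 100 °C
Reagents that add atoms: sodium methoxide, [Na+].[O-]C
Why: Copper-catalysed Ullmann-type methoxylation replaces both aryl bromides by methoxide.

Step 4
Reactants: 4 1,4,5,8-tetramethoxynaphthalene
Product: 5 5,8-dimethoxy-1,4-naphthoquinone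
Conditions: (NH4)2Ce(NO3)6 (2.2 equiv), MeCN/H2O, 0 °C to rt
Reagents that add atoms: water, O
Why: Oxidative demethylation by tetravalent cerium turns one hydroquinone dimethyl ether ring into the quinone (oxygen from water, methyl groups lost as methanol), and the electron-poor product resists a second oxidation.

Step 5
Reactants: 5 5,8-dimethoxy-1,4-naphthoquinone
Product: 7 5,8-dimethoxynaphthalene-1,4-diyl diacetate, via hydroquinone 6 (not isolated)
Conditions: Zn dust (5 equiv), Ac2O, NaOAc (cat.), 60 °C
Reagents that add atoms: acetic anhydride, CC(=O)OC(C)=O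
Why: Reductive acetylation: zinc reduces the quinone and the air-sensitive diol is trapped at once by Ac2O, which swaps two methyl ethers for acetates that can be removed at the end without oxidant or Lewis acid.

Step 6
Reactants: 7 5,8-dimethoxynaphthalene-1,4-diyl diacetate
Product: 9 6-formyl-5,8-dimethoxynaphthalene-1,4-diyl diacetate, via chloro ether 8 (not isolated)
Conditions: Cl2CHOMe (1.5 equiv), TiCl4 (3 equiv), CH2Cl2, −10 to 0 °C; then ice-water
Reagents that add atoms: dichloromethyl methyl ether, COC(Cl)Cl; water, O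
Why: Rieche formylation (Friedel–Crafts type) attacks ortho to methoxy on the only activated ring, where C6 and C7 are equivalent by symmetry, and aqueous hydrolysis of the chloro ether gives the aldehyde.

Step 7
Reactants: 9 6-formyl-5,8-dimethoxynaphthalene-1,4-diyl diacetate; 10 allylmagnesium bromide
Product: 13 6-[(1S)-1-hydroxybut-3-en-1-yl]-5,8-dimethoxynaphthalene-1,4-diyl diacetate, via B-allyldiisopinocampheylborane 11 (not isolated), via borinate ester 12 (not isolated)
Conditions: 10, (−)-Ipc2BOMe [from (+)-α-pinene] (1.25 equiv), Et2O, 0 °C to rt, Mg salts filtered off; then 9 in THF, −78 °C, 3 h; then 8-hydroxyquinoline, MeOH, rt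
Reagents that add atoms: none
Why: Brown asymmetric allylboration (carbonyl allylation) through a closed chair transition state, in which the isopinocampheyl ligands derived from (+)-α-pinene direct the allyl group to the Si face of the aryl aldehyde and so set the (S)-carbinol (typically ≥ 90% ee), while the non-oxidative, base-free oxinate work-up spares the aryl acetates.

Step 8
Reactants: 13 6-[(1S)-1-hydroxybut-3-en-1-yl]-5,8-dimethoxynaphthalene-1,4-diyl diacetate; 14 2-methyl-2-butene
Product: 15 6-[(1S)-1-hydroxy-4-methylpent-3-en-1-yl]-5,8-dimethoxynaphthalene-1,4-diyl diacetate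
Conditions: 14 (excess, co-solvent), second-generation Grubbs catalyst RuCl2(=CHPh)(H2IMes)(PCy3) (5 mol%), CH2Cl2, 40 °C, sealed tube
Reagents that add atoms: none
Why: Olefin cross-metathesis of the terminal alkene with excess 2-methyl-2-butene installs the isopropylidene terminus with loss of propene and leaves the carbinol stereocentre untouched.

Step 9
Reactants: 15 6-[(1S)-1-hydroxy-4-methylpent-3-en-1-yl]-5,8-dimethoxynaphthalene-1,4-diyl diacetate; 16 3-methylbut-2-enoic acid
Product: 18 5,8-dimethoxy-6-{(1S)-4-methyl-1-[(3-methylbut-2-enoyl)oxy]pent-3-en-1-yl}naphthalene-1,4-diyl diacetate, via O-acylisourea 17 (not isolated)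
Conditions: DCC (1.5 equiv), DMAP (0.1 equiv), CH2Cl2, 0 °C to rt
Reagents that add atoms: none
Why: Steglich esterification acylates the oxygen only, so the (S) configuration is retained, and using the free acid with DCC and little DMAP avoids the ketene-derived deconjugation seen with the acid chloride.

Step 10
Reactants: 18 5,8-dimethoxy-6-{(1S)-4-methyl-1-[(3-methylbut-2-enoyl)oxy]pent-3-en-1-yl}naphthalene-1,4-diyl diacetate
Product: 19 2-{(1S)-4-methyl-1-[(3-methylbut-2-enoyl)oxy]pent-3-en-1-yl}-1,4-dioxo-1,4-dihydronaphthalene-5,8-diyl diacetate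
Conditions: (NH4)2Ce(NO3)6 (2.5 equiv), MeCN/H2O (4:1), 0 °C, 15 min
Reagents that add atoms: water, O
Why: Oxidative demethylation by tetravalent cerium can only take place on the dimethoxy ring (the acetoxy ring is deactivated), so the quinone forms regioselectively on the ring bearing the side chain, without a free hydroquinone intermediate that could expel the benzylic ester.

Step 11
Reactants: 19 2-{(1S)-4-methyl-1-[(3-methylbut-2-enoyl)oxy]pent-3-en-1-yl}-1,4-dioxo-1,4-dihydronaphthalene-5,8-diyl diacetate
Product: 20 alkannin β,β-dimethylacrylate, (1S)-1-(5,8-dihydroxy-1,4-dioxo-1,4-dihydronaphthalen-2-yl)-4-methylpent-3-en-1-yl 3-methylbut-2-enoate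
Conditions: K2CO3 (2.2 equiv), MeOH, argon, 0 °C, 20 min; then AcOH
Reagents that add atoms: none
Why: Chemoselective transesterification: the two phenolic acetates peri to the quinone carbonyls are activated aryl esters and are methanolysed far faster than the hindered, conjugated secondary 3-methylbut-2-enoate, and the short cold exposure does not touch the stereocentre.

**Compound list**

1 | 1,5-dihydroxynaphthalene | Oc1cccc2c(O)cccc12 | starting material
2 | 1,5-dimethoxynaphthalene | COc1cccc2c(OC)cccc12 | intermediate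
3 | 4,8-dibromo-1,5-dimethoxynaphthalene | COc1ccc(Br)c2c(OC)ccc(Br)c12 | intermediate
4 | 1,4,5,8-tetramethoxynaphthalene | COc1ccc(OC)c2c(OC)ccc(OC)c12 | intermediate
5 | 5,8-dimethoxy-1,4-naphthoquinone | COc1ccc(OC)c2C(=O)C=CC(=O)c12 | intermediate
6 | 5,8-dimethoxynaphthalene-1,4-diol (formed as its zinc salt) | COc1ccc(OC)c2c(O)ccc(O)c12 | intermediate
7 | 5,8-dimethoxynaphthalene-1,4-diyl diacetate | COc1ccc(OC)c2c(OC(C)=O)ccc(OC(C)=O)c12 | intermediate
8 | 6-[chloro(methoxy)methyl]-5,8-dimethoxynaphthalene-1,4-diyl diacetate (racemic) | COC(Cl)c1cc(OC)c2c(OC(C)=O)ccc(OC(C)=O)c2c1OC | intermediate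
9 | 6-formyl-5,8-dimethoxynaphthalene-1,4-diyl diacetate | O=Cc1cc(OC)c2c(OC(C)=O)ccc(OC(C)=O)c2c1OC | intermediate
10 | allylmagnesium bromide | C=CC[Mg]Br | starting material
11 | B-allyldiisopinocampheylborane, Ipc groups from (+)-α-pinene | C=CCB([C@@H]1C[C@@H]2C[C@@H](C2(C)C)[C@H]1C)[C@@H]1C[C@@H]2C[C@@H](C2(C)C)[C@H]1C | intermediate
12 | (1S)-1-(5,8-diacetoxy-1,4-dimethoxynaphthalen-2-yl)but-3-en-1-yl diisopinocampheylborinate | C=CC[C@H](OB([C@@H]1C[C@@H]2C[C@@H](C2(C)C)[C@H]1C)[C@@H]1C[C@@H]2C[C@@H](C2(C)C)[C@H]1C)c1cc(OC)c2c(OC(C)=O)ccc(OC(C)=O)c2c1OC | intermediate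
13 | 6-[(1S)-1-hydroxybut-3-en-1-yl]-5,8-dimethoxynaphthalene-1,4-diyl diacetate | C=CC[C@H](O)c1cc(OC)c2c(OC(C)=O)ccc(OC(C)=O)c2c1OC | intermediate
14 | 2-methyl-2-butene | CC=C(C)C | starting material
15 | 6-[(1S)-1-hydroxy-4-methylpent-3-en-1-yl]-5,8-dimethoxynaphthalene-1,4-diyl diacetate | CC(C)=CC[C@H](O)c1cc(OC)c2c(OC(C)=O)ccc(OC(C)=O)c2c1OC | intermediate
16 | 3-methylbut-2-enoic acid | CC(C)=CC(=O)O | starting material
17 | O-(3-methylbut-2-enoyl)-N,N'-dicyclohexylisourea | CC(C)=CC(=O)OC(=NC1CCCCC1)NC1CCCCC1 | intermediate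
18 | 5,8-dimethoxy-6-{(1S)-4-methyl-1-[(3-methylbut-2-enoyl)oxy]pent-3-en-1-yl}naphthalene-1,4-diyl diacetate | CC(C)=CC[C@H](OC(=O)C=C(C)C)c1cc(OC)c2c(OC(C)=O)ccc(OC(C)=O)c2c1OC | intermediate
19 | 2-{(1S)-4-methyl-1-[(3-methylbut-2-enoyl)oxy]pent-3-en-1-yl}-1,4-dioxo-1,4-dihydronaphthalene-5,8-diyl diacetate | CC(C)=CC[C@H](OC(=O)C=C(C)C)C1=CC(=O)c2c(OC(C)=O)ccc(OC(C)=O)c2C1=O | intermediate
20 | alkannin β,β-dimethylacrylate, (1S)-1-(5,8-dihydroxy-1,4-dioxo-1,4-dihydronaphthalen-2-yl)-4-methylpent-3-en-1-yl 3-methylbut-2-enoate | CC(C)=CC[C@H](OC(=O)C=C(C)C)C1=CC(=O)c2c(O)ccc(O)c2C1=O | target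

**Step count and risks**

Total step count: 11. Longest linear sequence: 11 steps (1 to 20).

Steps most likely to fail:

- **Step 6 (Rieche formylation of 7).** TiCl4 may complex or cleave the aryl acetates, or the arene may react sluggishly. Fallback: set out from 4 and formylate before the protecting-group swap. Vilsmeier–Haack formylation (POCl3, DMF, then aqueous NaOAc) gives 1,4,5,8-tetramethoxynaphthalene-2-carbaldehyde F1. (NH4)2Ce(NO3)6 in MeCN/H2O then oxidises the formyl-free, more electron-rich ring to 6-formyl-5,8-dimethoxy-1,4-naphthoquinone F2. Na2S2O4 (EtOAc/H2O) reduces this to 5,8-dihydroxy-1,4-dimethoxynaphthalene-2-carbaldehyde F3, which is acetylated at once (Ac2O, pyridine) and comes back to the route at 9.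

- **Step 7 (asymmetric allylboration).** The ee may be insufficient with this hindered aldehyde, or the aryl acetates may suffer. Fallback: set out from 9 and move the stereocontrol to a ketone reduction. Barbier allylation (allyl bromide, Zn, THF/saturated aqueous NH4Cl) gives racemic 6-(1-hydroxybut-3-en-1-yl)-5,8-dimethoxynaphthalene-1,4-diyl diacetate F4. Cross-metathesis with 14 as in step 8 gives racemic 6-(1-hydroxy-4-methylpent-3-en-1-yl)-5,8-dimethoxynaphthalene-1,4-diyl diacetate F5. Dess–Martin oxidation (NaHCO3-buffered, to keep the β,γ-olefin in place) gives 5,8-dimethoxy-6-(4-methylpent-3-enoyl)naphthalene-1,4-diyl diacetate F6. Corey–Bakshi–Shibata reduction with (R)-Me-CBS and catecholborane (toluene, −78 °C; aryl as the large group gives the (S)-alcohol) comes back to the route at 15.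

- **Step 11 (selective removal of the aryl acetates).** The side-chain ester may be partly cleaved, or the naphthazarin may degrade in base. Fallback: set out from 15 and install the ester last. (NH4)2Ce(NO3)6 oxidation of the free alcohol gives 2-[(1S)-1-hydroxy-4-methylpent-3-en-1-yl]-1,4-dioxo-1,4-dihydronaphthalene-5,8-diyl diacetate F7. K2CO3/MeOH removes both acetates, with no competing ester present, to give alkannin F8. Steglich esterification with 16 (DCC, DMAP, CH2Cl2, 0 °C) acylates only the side-chain hydroxyl, because the two peri-hydroxyls are hydrogen-bonded to the quinone carbonyls, and comes back to the route at 20.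

**Further compounds**

F1 | step 6 | 1,4,5,8-tetramethoxynaphthalene-2-carbaldehyde | COc1ccc(OC)c2c(OC)c(C=O)cc(OC)c12
F2 | step 6 | 6-formyl-5,8-dimethoxy-1,4-naphthoquinone | O=Cc1cc(OC)c2C(=O)C=CC(=O)c2c1OC
F3 | step 6 | 5,8-dihydroxy-1,4-dimethoxynaphthalene-2-carbaldehyde | O=Cc1cc(OC)c2c(O)ccc(O)c2c1OC
F4 | step 7 | racemic 6-(1-hydroxybut-3-en-1-yl)-5,8-dimethoxynaphthalene-1,4-diyl diacetate | C=CCC(O)c1cc(OC)c2c(OC(C)=O)ccc(OC(C)=O)c2c1OC
F5 | step 7 | racemic 6-(1-hydroxy-4-methylpent-3-en-1-yl)-5,8-dimethoxynaphthalene-1,4-diyl diacetate | CC(C)=CCC(O)c1cc(OC)c2c(OC(C)=O)ccc(OC(C)=O)c2c1OC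
F6 | step 7 | 5,8-dimethoxy-6-(4-methylpent-3-enoyl)naphthalene-1,4-diyl diacetate | CC(C)=CCC(=O)c1cc(OC)c2c(OC(C)=O)ccc(OC(C)=O)c2c1OC
F7 | step 11 | 2-[(1S)-1-hydroxy-4-methylpent-3-en-1-yl]-1,4-dioxo-1,4-dihydronaphthalene-5,8-diyl diacetate | CC(C)=CC[C@H](O)C1=CC(=O)c2c(OC(C)=O)ccc(OC(C)=O)c2C1=O
F8 | step 11 | alkannin, 5,8-dihydroxy-2-[(1S)-1-hydroxy-4-methylpent-3-en-1-yl]naphthalene-1,4-dione | CC(C)=CC[C@H](O)C1=CC(=O)c2c(O)ccc(O)c2C1=O
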